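A small charge of catalyst is the question here: in Tuesday's run c(catalyst) is 0.260 mM, and I wanted the target at 150 min.

| setting | Monday's | Thursday's | Saturday's | Wednesday's | Tuesday's |
|---|---|---|---|---|---|
| substrate | 80.0 mM | 40.0 mM | 80.0 mM | 80.0 mM | 80.0 mM |
| coupling partner | 88.0 mM | 48.0 mM | 44.0 mM | 88.0 mM | 44.0 mM |
| catalyst | 0.800 mM | 0.800 mM | 0.800 mM | 1.20 mM | 0.260 mM |
| time |  |  |  |  | 150 min |

- Monday's run (time / min: [target] / mM): 6.0: 4.4; 11: 7.8; 22: 14.6; 41: 22.8; 79: 33.6; 150: 40.7
- Thursday's run (time / min: [target] / mM): 6.0: 1.5; 11: 3.3; 22: 5.3; 41: 8.5; 79: 14.8; 150: 20.5
- Saturday's run (time / min: [target] / mM): 6.0: 2.6; 11: 4.1; 22: 8.1; 41: 12.7; 79: 18.3; 150: 23.2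
- Wednesday's run (time / min: [target] / mM): 6.0: 4.7; 11: 9.3; 22: 17.3; 41: 26.5; 79: 39.0; 150: 48.5

(standard deviation of a reading: 0.4 mM)

1. the exponent of [catalyst] in the starting rate at the charge of the Monday's run (at the point where two percent of the substrate have become target)
2. the exponent of [coupling partner] in the starting rate at the charge of the Monday's run (at the point where two percent of the substrate have become target)
3. target in the Tuesday's run at 150 min, as a share of the substrate charged

- Overall: substrate + coupling partner -> target, with catalyst as catalyst.
- Constant volume, constant temperature.
- What is held in complexes is read along with the free species.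
- "The second partner" is coupling partner.
- An order is taken over about fifteen percent of the charge, up and down.

1. Monday's and Wednesday's runs share c(substrate) and c(coupling partner), but c(catalyst) is 0.800 mM against 1.20 mM. At 150 min they hold 40.7 mM and 48.5 mM of target, a ratio of 1.19, although the loading rose by 1.50.

2. I wrote the target as a sum of two parts and solved each end. At zero catalyst, I supposed an uncatalysed background reaction. At the other end, I supposed a catalysed part growing as c(catalyst) to a power n. I defined the background share as the fraction of Monday's target at 150 min that needs no catalyst. The ratio in step 1 then equals this share plus the remainder multiplied by the loading ratio to the power n.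

3. The ratio in step 1 does not choose n. I committed to n = 2, my guess of two catalyst units per turnover, which gives a background share of 84.7%. With n = 1, the share is 61.7%.

4. In this sum, the catalyst exponent near Monday's charge is n times the catalysed fraction. Taking the share at 150 min for the start as well, I reckoned 0.307.

5. Saturday's and Monday's readings at 22 min give a partner exponent of 0.850, as a reading. I took it as near 1 for both parts, so I carried the share to Saturday's run, whose substrate and partner charges match Tuesday's.

6. Tuesday's catalyst is 0.325 of Saturday's, so I took the catalysed part down to 0.106 of its Saturday value and held the background part as it was. From Saturday's 23.2 mM, I reckoned 20.0 mM, or 25.0% of the substrate charged. With n = 1, the figure is 21.5%.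

The forecast gave 0.5 for the catalyst exponent, 0.93 for the partner exponent and 17.5% for Tuesday's run, with the weak catalyst response “suggesting a dimer-like reservoir”. Its share of 17.5% is lower than my 25.0%.

The simulation gave a catalyst exponent of 0.24, a partner exponent of 1.0 and 26.3% of the substrate charged for Tuesday's run.

    catalyst + substrate ⇌ catalyst-substrate complex, settled at all times (175.0 /M)
    catalyst + coupling partner ⇌ catalyst-reagent complex, settled at all times (4.110 /M)
    catalyst-substrate complex + catalyst-reagent complex → target + 2 catalyst (6960 /M/min)
    target → decomposed product (0.003174 /min)
    substrate + coupling partner → target (0.1050 /M/min)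

Tuesday's run proves the reason: with the conversion of substrate and coupling partner into target taken away, its target falls from 26.3% to 0.769%. That uncatalysed step is what my background share of 84.7%, taken on Monday's target at 150 min, stood for. On Monday's charge, removing the same step lifts the catalyst exponent from 0.24 to 2.1, which puts the background share of Monday's starting rate at 88.6%.

(All runs were computed from invented constants.)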